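The 2-(2-hydroxypropan-2-yl)-2,3-dihydrobenzofuran hides an isoprene unit: C3, C2 and the three side-chain carbons, joined to the resorcinol ring through C3a and O1. Both ring bonds (C3a–C3 and O1–C2) are therefore made in one enantioselective palladium-catalysed heteroannulation of isoprene with 1-(2,4-dihydroxy-5-iodophenyl)ethanone, an iodophenol that already carries the future C5 acetyl and C6 hydroxyl groups. This single operation closes the dihydrofuran ring and sets C2 as (S). The alkene is then hydrated, the acetyl group is turned into a silyl enol ether, and a catalyst-controlled Mukaiyama aldol with 2,2-dimethylchroman-6-carbaldehyde installs the (S)-carbinol before global desilylation.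

Key step: step 2

Assumption: where an enantioselective catalyst is named, the antipode meant is the one expected to give the configuration drawn; if the sense of induction proves opposite, its mirror image is used.

Step 1
Reactants: 1 2,4-dihydroxyacetophenone
Product: 2 1-(2,4-dihydroxy-5-iodophenyl)ethanone
Conditions: ICl (1.0 equiv), AcOH, 25 °C
Reagents that add atoms: iodine monochloride, ClI
Why: Electrophilic aromatic iodination should go to C5, which is ortho to the free 4-hydroxyl and para to the chelated 2-hydroxyl and is less hindered than C3 between the two oxygens.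

Step 2
Reactants: 2 1-(2,4-dihydroxy-5-iodophenyl)ethanone; 3 isoprene
Product: 4 (S)-1-[6-hydroxy-2-(prop-1-en-2-yl)-2,3-dihydrobenzofuran-5-yl]ethanone
Conditions: Pd2(dba)3·CHCl3 (2.5 mol%), chiral sulfinamide–monophosphine ligand (10 mol%), PhONa (2 equiv), isoprene (5 equiv), CH2Cl2, 40 °C, sealed tube
Reagents that add atoms: none
Why: Zerovalent palladium inserts into the C–I bond of 2, the arylpalladium adds across the unsubstituted vinyl group of isoprene with the aryl on the terminal CH2 (forming C3a–C3), and the resulting 2-methyl-substituted π-allylpalladium is attacked by the neighbouring phenoxide at its internal terminus (forming O1–C2), releasing zerovalent palladium. The closest known reaction type is the palladium-catalysed heteroannulation of ortho-halophenols with 1,3-dienes (Larock annulation, a Heck/Tsuji–Trost cascade), which is established in enantioselective form with chiral monophosphines. The dihydrofuran ring closes by a 5-exo intramolecular allylic substitution, whereas attack at the distal CH2 terminus would require a seven-membered ring. The C2 stereocentre is set under catalyst control: the chiral phosphine differentiates the two faces of the π-allyl complex, which can interconvert through its unsubstituted terminus, and the phenoxide attacks anti to palladium. Two selectivities are needed: aryl delivery to the methyl-free alkene terminus, secured by sterics and by the more stabilised allyl that results, and ring closure through the 4-hydroxyl only, secured because it alone is ortho to the carbon–palladium bond. The 2-hydroxyl is meta to that bond and hydrogen-bonded to the acetyl group, so the precursor needs no protecting group.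

Step 3
Reactants: 4 (S)-1-[6-hydroxy-2-(prop-1-en-2-yl)-2,3-dihydrobenzofuran-5-yl]ethanone
Product: 5 (S)-1-[6-hydroxy-2-(2-hydroxypropan-2-yl)-2,3-dihydrobenzofuran-5-yl]ethanone
Conditions: Co(acac)2 (20 mol%), PhSiH3 (2 equiv), O2 (1 atm), THF/i-PrOH, 25 °C
Reagents that add atoms: dioxygen, O=O
Why: Mukaiyama hydration, in which hydrogen-atom transfer from a cobalt hydride to the 1,1-disubstituted alkene gives the tertiary radical that is trapped by O2 and reduced to the Markovnikov tertiary alcohol under neutral conditions, should leave the chelated phenol, the aryl ketone and the adjacent C2 stereocentre untouched.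

Step 4
Reactants: 5 (S)-1-[6-hydroxy-2-(2-hydroxypropan-2-yl)-2,3-dihydrobenzofuran-5-yl]ethanone
Product: 6 (S)-6-(triethylsilyloxy)-2-[2-(triethylsilyloxy)propan-2-yl]-5-[1-(triethylsilyloxy)ethenyl]-2,3-dihydrobenzofuran
Conditions: TESOTf (3.6 equiv), Et3N (6 equiv), CH2Cl2, 0 → 25 °C
Reagents that add atoms: triethylsilyl trifluoromethanesulfonate, CC[Si](CC)(CC)OS(=O)(=O)C(F)(F)F
Why: Silyl triflate and amine base silylate the phenol and the tertiary alcohol and at the same time convert the methyl ketone into its silyl enol ether (soft enolisation), so protection and nucleophile activation cost one step and all silicon groups can later leave together.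

Step 5
Reactants: 7 4-hydroxybenzaldehyde; 3 isoprene
Product: 9 2,2-dimethylchroman-6-carbaldehyde, via 4-hydroxy-3-(3-methylbut-2-enyl)benzaldehyde 8 (not isolated)
Conditions: Amberlyst 15 (sulfonic acid resin), isoprene (3 equiv), heptane/THF, 65 °C, sealed vessel
Reagents that add atoms: none
Why: Acid-catalysed Friedel–Crafts prenylation ortho to the phenol (the para position is blocked by the formyl group) followed by Markovnikov hydroalkoxylation of the prenyl alkene through the tertiary cation closes the 2,2-dimethylchroman, a known one-pot chroman synthesis from acylphenols and isoprene.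

Step 6
Reactants: 6 (S)-6-(triethylsilyloxy)-2-[2-(triethylsilyloxy)propan-2-yl]-5-[1-(triethylsilyloxy)ethenyl]-2,3-dihydrobenzofuran; 9 2,2-dimethylchroman-6-carbaldehyde
Product: 11 (S)-3-(2,2-dimethylchroman-6-yl)-3-hydroxy-1-{(S)-6-(triethylsilyloxy)-2-[2-(triethylsilyloxy)propan-2-yl]-2,3-dihydrobenzofuran-5-yl}propan-1-one, via trichlorosilyl aldolate 10 (not isolated)
Conditions: SiCl4 (1.5 equiv), chiral binaphthyldiamine-derived bisphosphoramide (5 mol%, antipode for Si-face addition), i-Pr2NEt (10 mol%), CH2Cl2, −78 °C; then sat. aq. NaHCO3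
Reagents that add atoms: none
Why: In this Lewis-base-activated Mukaiyama aldol the bisphosphoramide ionises SiCl4 to a chiral trichlorosilyl cation that binds the aromatic aldehyde, and the enol silane adds through an open transition state to the Si face, setting the (S)-carbinol under catalyst control while the remote C2 centre is untouched.

Step 7
Reactants: 11 (S)-3-(2,2-dimethylchroman-6-yl)-3-hydroxy-1-{(S)-6-(triethylsilyloxy)-2-[2-(triethylsilyloxy)propan-2-yl]-2,3-dihydrobenzofuran-5-yl}propan-1-one
Product: 12 (S)-3-(2,2-dimethylchroman-6-yl)-3-hydroxy-1-[(S)-6-hydroxy-2-(2-hydroxypropan-2-yl)-2,3-dihydrobenzofuran-5-yl]propan-1-one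
Conditions: Et3N·3HF (excess), THF, 25 °C
Reagents that add atoms: none
Why: Fluoride-mediated desilylation with a nearly neutral amine hydrofluoride should remove the aryl and tertiary triethylsilyl ethers without retro-aldol cleavage, dehydration to the chalcone or any change at the two stereocentres.

Compound list
1 | 2,4-dihydroxyacetophenone | CC(=O)c1ccc(O)cc1O | starting material
2 | 1-(2,4-dihydroxy-5-iodophenyl)ethanone | CC(=O)c1cc(I)c(O)cc1O | intermediate
3 | isoprene (2-methylbuta-1,3-diene) | CC(=C)C=C | starting material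
4 | (S)-1-[6-hydroxy-2-(prop-1-en-2-yl)-2,3-dihydrobenzofuran-5-yl]ethanone | CC(=O)c1cc2c(cc1O)O[C@H](C(C)=C)C2 | intermediate
5 | (S)-1-[6-hydroxy-2-(2-hydroxypropan-2-yl)-2,3-dihydrobenzofuran-5-yl]ethanone | CC(=O)c1cc2c(cc1O)O[C@H](C(C)(C)O)C2 | intermediate
6 | (S)-6-(triethylsilyloxy)-2-[2-(triethylsilyloxy)propan-2-yl]-5-[1-(triethylsilyloxy)ethenyl]-2,3-dihydrobenzofuran | C=C(O[Si](CC)(CC)CC)c1cc2c(cc1O[Si](CC)(CC)CC)O[C@H](C(C)(C)O[Si](CC)(CC)CC)C2 | intermediate
7 | 4-hydroxybenzaldehyde | O=Cc1ccc(O)cc1 | starting material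
8 | 4-hydroxy-3-(3-methylbut-2-enyl)benzaldehyde | CC(C)=CCc1cc(C=O)ccc1O | intermediate
9 | 2,2-dimethylchroman-6-carbaldehyde | CC1(C)CCc2cc(C=O)ccc2O1 | intermediate
10 | trichlorosilyl aldolate: (S)-3-(2,2-dimethylchroman-6-yl)-3-(trichlorosilyloxy)-1-{(S)-6-(triethylsilyloxy)-2-[2-(triethylsilyloxy)propan-2-yl]-2,3-dihydrobenzofuran-5-yl}propan-1-one | CC1(C)CCc2cc([C@@H](O[Si](Cl)(Cl)Cl)CC(=O)c3cc4c(cc3O[Si](CC)(CC)CC)O[C@H](C(C)(C)O[Si](CC)(CC)CC)C4)ccc2O1 | intermediate
11 | (S)-3-(2,2-dimethylchroman-6-yl)-3-hydroxy-1-{(S)-6-(triethylsilyloxy)-2-[2-(triethylsilyloxy)propan-2-yl]-2,3-dihydrobenzofuran-5-yl}propan-1-one | CC1(C)CCc2cc([C@@H](O)CC(=O)c3cc4c(cc3O[Si](CC)(CC)CC)O[C@H](C(C)(C)O[Si](CC)(CC)CC)C4)ccc2O1 | intermediate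
12 | (S)-3-(2,2-dimethylchroman-6-yl)-3-hydroxy-1-[(S)-6-hydroxy-2-(2-hydroxypropan-2-yl)-2,3-dihydrobenzofuran-5-yl]propan-1-one | CC1(C)CCc2cc([C@@H](O)CC(=O)c3cc4c(cc3O)O[C@H](C(C)(C)O)C4)ccc2O1 | target

Total step count: 7. Longest linear sequence: 6 steps (steps 1, 2, 3, 4, 6, 7); step 5 is a one-step side branch.

Steps most likely to fail

Step 2. The arylpalladium could add to the methyl-bearing alkene terminus and lead to the 2-methyl-2-vinyl ring. The acyl-deactivated phenoxide could also trap the π-allyl too slowly, so that β-hydride elimination to aryl dienes competes, or the ligand could discriminate the π-allyl faces poorly. The fallback sets out from 1 and returns at 5, bypassing 4 and step 3. Friedel–Crafts prenylation of 1 (2-methylbut-3-en-2-ol, BF3·OEt2, dioxane, 25 °C) should give 1-[2,4-dihydroxy-5-(3-methylbut-2-en-1-yl)phenyl]ethanone F1. Selective silylation of the non-chelated 4-hydroxyl (TBSCl, imidazole, DMF) gives 1-[4-(tert-butyldimethylsilyloxy)-2-hydroxy-5-(3-methylbut-2-en-1-yl)phenyl]ethanone F2. Shi epoxidation (fructose-derived ketone, Oxone, K2CO3-buffered MeCN/dimethoxymethane/water, 0 °C) gives the (R)-epoxide 1-[4-(tert-butyldimethylsilyloxy)-5-{[(2R)-3,3-dimethyloxiran-2-yl]methyl}-2-hydroxyphenyl]ethanone F3. TBAF in THF then frees the phenoxide, which opens the epoxide at the secondary carbon in a 5-exo mode with inversion to give 5.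

Step 6. The bulky ortho-silyloxyaryl enol silane could add with poor facial discrimination, or the electron-rich aldehyde could react so slowly that the enol ether is lost by protodesilylation. Diastereomers from imperfect control in either asymmetric step would have to be separated at 11. The fallback sets out from 5 and returns at 12 through an epoxy ketone:
- Allylation of the chelated phenol (allyl bromide, K2CO3, DMF, 60 °C) should give 1-[(2S)-6-(allyloxy)-2-(2-hydroxypropan-2-yl)-2,3-dihydrobenzofuran-5-yl]ethanone F4.
- Claisen–Schmidt condensation with 9 (KOH, EtOH, 25 °C) gives the (E)-chalcone F5.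
- Juliá–Colonna epoxidation (poly-D-leucine, urea–H2O2, DBU, THF) gives the (2S,3R)-epoxy ketone F6, whose benzylic C–O bond already has the configuration of the target carbinol.
- SmI2 (THF/MeOH, −78 °C) cleaves only the C–O bond next to the carbonyl and gives the O-allyl aldol F7.
- Pd(PPh3)4 with morpholine in THF removes the allyl group to give 12.

Step 5. The formyl-deactivated phenol could alkylate slowly while isoprene oligomerises on the resin, and over-alkylation could erode the material balance. The fallback sets out from 7 and returns at 9. Etherification with 3-chloro-3-methylbut-1-yne (K2CO3, KI, CuI cat., acetone, reflux) gives 4-[(2-methylbut-3-yn-2-yl)oxy]benzaldehyde F8. Aryl propargyl ether Claisen rearrangement with electrocyclisation (N,N-diethylaniline, 190 °C) gives 2,2-dimethyl-2H-chromene-6-carbaldehyde F9. Hydrogenation of the styrenic alkene (H2 1 atm, palladium on carbon, EtOAc, stopped after one equivalent) gives 9.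

Further compounds
F1 | step 2 | 1-[2,4-dihydroxy-5-(3-methylbut-2-en-1-yl)phenyl]ethanone | CC(=O)c1cc(CC=C(C)C)c(O)cc1O
F2 | step 2 | 1-[4-(tert-butyldimethylsilyloxy)-2-hydroxy-5-(3-methylbut-2-en-1-yl)phenyl]ethanone | CC(=O)c1cc(CC=C(C)C)c(O[Si](C)(C)C(C)(C)C)cc1O
F3 | step 2 | 1-[4-(tert-butyldimethylsilyloxy)-5-{[(2R)-3,3-dimethyloxiran-2-yl]methyl}-2-hydroxyphenyl]ethanone | CC(=O)c1cc(C[C@H]2OC2(C)C)c(O[Si](C)(C)C(C)(C)C)cc1O
F4 | step 6 | 1-[(2S)-6-(allyloxy)-2-(2-hydroxypropan-2-yl)-2,3-dihydrobenzofuran-5-yl]ethanone | CC(=O)c1cc2c(cc1OCC=C)O[C@H](C(C)(C)O)C2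
F5 | step 6 | (E)-1-[(2S)-6-(allyloxy)-2-(2-hydroxypropan-2-yl)-2,3-dihydrobenzofuran-5-yl]-3-(2,2-dimethylchroman-6-yl)prop-2-en-1-one | CC1(C)CCc2cc(/C=C/C(=O)c3cc4c(cc3OCC=C)O[C@H](C(C)(C)O)C4)ccc2O1
F6 | step 6 | [(2S)-6-(allyloxy)-2-(2-hydroxypropan-2-yl)-2,3-dihydrobenzofuran-5-yl][(2S,3R)-3-(2,2-dimethylchroman-6-yl)oxiran-2-yl]methanone | O=C(c1cc2c(cc1OCC=C)O[C@H](C(C)(C)O)C2)[C@H]1O[C@@H]1c3ccc4OC(C)(C)CCc4c3
F7 | step 6 | (S)-1-[(2S)-6-(allyloxy)-2-(2-hydroxypropan-2-yl)-2,3-dihydrobenzofuran-5-yl]-3-(2,2-dimethylchroman-6-yl)-3-hydroxypropan-1-one | CC1(C)CCc2cc([C@@H](O)CC(=O)c3cc4c(cc3OCC=C)O[C@H](C(C)(C)O)C4)ccc2O1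
F8 | step 5 | 4-[(2-methylbut-3-yn-2-yl)oxy]benzaldehyde | C#CC(C)(C)Oc1ccc(C=O)cc1
F9 | step 5 | 2,2-dimethyl-2H-chromene-6-carbaldehyde | CC1(C)C=Cc2cc(C=O)ccc2O1
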